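**Plan**

1. Retrosynthesis: cut the exocyclic amidine C–N bond between the 2-amino nitrogen and the imidazolinedione ring (back to 1-methylparabanic acid), return the carbinol to the C4 aroyl ketone and the 2-amino group to a benzamide, then cut N3–C4 of the imidazole.
2. What allows that cut: N1(Me)–C2(N)=N3 of the 2-aminoimidazole, next to an acyl-bearing C4, is the exocyclic N–C3=N2 of a 3-amino-1,2,4-oxadiazole, whose weak O1–N2 bond can be given up for N3–C4 when an enaminone α-carbon attacks N2.
3. The enaminone is cut at its N–C bond (aza-Michael addition of the N-methylaminooxadiazole to an ynone) and the ynone at its acyl–alkyne bond (acetylide plus Weinreb amide).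
4. Forward: chain assembly to the ynone, N–C bond to the tertiary enaminone, then the imidazole, the only ring built (the oxadiazole is consumed into the 2-benzamido group); the imidazolinedione ring is attached preformed in the last step.
5. Stereochemistry: the single carbinol centre (R) comes from catalyst-controlled transfer hydrogenation of the C4 ketone with RuCl[(R,R)-TsDPEN](p-cymene), placed after the only acidic step and before the neutral final condensation.

Key step: step 4

Assumption: in the transfer hydrogenation the imidazolyl ring is taken to occupy the aryl site of the usual transition-state model, which is why the (R,R) ligand is chosen; the sense of induction is to be confirmed on the first sample.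
Assumption: the compounds marked as starting materials in the list are taken as catalogue items.

**Route**

Step 1
Reactants: 1 3-(4-methoxyphenyl)-1-propyne; 2 N,4-dimethoxy-N-methylbenzamide
Product: 5 1,4-bis(4-methoxyphenyl)but-2-yn-1-one, via lithium acetylide 3 (not isolated), via tetrahedral lithium adduct 4 (not isolated)
Conditions: n-BuLi (1.0 equiv), THF, −78 °C; then 2, −78 to −20 °C; cold 1 M HCl
Reagents that add atoms: none
Why: Weinreb ketone synthesis: one equivalent of n-BuLi at −78 °C removes only the acetylenic proton, the acetylide adds once to the N-methoxy-N-methylamide because the chelated adduct 4 holds until the quench, and cold acid protonates the released N,O-dimethylhydroxylamine before it can add to the ynone.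

Step 2
Reactants: 6 3-amino-5-phenyl-1,2,4-oxadiazole
Product: 8 N-methyl-5-phenyl-1,2,4-oxadiazol-3-amine, via ethyl formimidate 7 (not isolated)
Conditions: HC(OEt)3, TsOH (cat.), 140 °C, EtOH distilled off; evaporate; NaBH4, EtOH, 0 °C to rt
Reagents that add atoms: triethyl orthoformate, CCOC(OCC)OCC
Why: Formimidate route to a mono-N-methyl heteroarylamine (orthoester condensation, then borohydride reduction): the amine can react only once with the orthoester, NaBH4 turns N=CH–OEt into N–CH3 by hydride addition, loss of ethoxide and a second hydride addition, and the 1,2,4-oxadiazole, whose amino group is never acylated or exposed to strong base, should be left intact.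

Step 3
Reactants: 8 N-methyl-5-phenyl-1,2,4-oxadiazol-3-amine; 5 1,4-bis(4-methoxyphenyl)but-2-yn-1-one
Product: 11 (E)-1,4-bis(4-methoxyphenyl)-3-[methyl(5-phenyl-1,2,4-oxadiazol-3-yl)amino]but-2-en-1-one, via lithium amide 9 (not isolated), via lithium allenolate 10 (not isolated)
Conditions: LiN(SiMe3)2, THF, −78 °C; then 5, −78 to −30 °C; AcOH, −78 °C
Reagents that add atoms: none
Why: Aza-Michael addition of a nitrogen anion to an ynone: the amine, too weakly nucleophilic in neutral form to condense with a diketone, adds as its lithium amide through the exocyclic nitrogen to the β-carbon of the alkynone, which alone decides that nitrogen ends on the benzyl-bearing carbon, and C-protonation of the allenolate gives the conjugated tertiary enaminone (drawn as the E isomer; the geometry has no bearing on step 4).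

Step 4
Reactants: 11 (E)-1,4-bis(4-methoxyphenyl)-3-[methyl(5-phenyl-1,2,4-oxadiazol-3-yl)amino]but-2-en-1-one
Product: 13 N-[4-(4-methoxybenzoyl)-5-(4-methoxybenzyl)-1-methyl-1H-imidazol-2-yl]benzamide, via 4H-imidazolium zwitterion 12 (not isolated)
Conditions: DMSO, 120 °C, argon
Reagents that add atoms: none
Why: Boulton–Katritzky-type ring transformation: rotation about the N–C bond of the push–pull enaminone brings its α-carbon (the CH between the amino-bearing carbon and the aroyl group) next to N2 of the oxadiazole, C–N2 bond formation is coupled to cleavage of the weak O1–N2 bond with the O1–C5(Ph)=N4 fragment released as a benzimidate that stays attached through N4 to the future C2, and zwitterion 12 passes its acidic C4–H to that benzimidate to give the aromatic imidazole and the benzamide N–H. The closest known reaction is the base-induced rearrangement of N-(1,2,4-oxadiazol-3-yl) β-enaminoketones into 2-acylamino-4-acylimidazoles; with the nitrogen fully substituted the neutral enamine carbon is the nucleophile, and heat in a dipolar aprotic solvent takes the place of the base. The imidazole closes in a five-membered exo mode at nitrogen (the breaking N–O bond lies outside the new ring) with the enamine C=C inside the ring, the same geometry as in the anionic precedent. No stereocentre results, since the sp3 C4 of 12 is lost on aromatisation. The step needs attack through the α-carbon and not through the benzylic carbon, which could close a five-membered ring as well; the absence of base keeps the benzylic CH2 out of the π system, so only the enaminone α-carbon is nucleophilic, and either alkene isomer can react because the attacking carbon is bonded directly to the amino-bearing carbon. An N–O bond is exchanged for C–N and an amide plus an aromatic imidazole are gained, so the isomerisation should be irreversible, and the N1-methyl, C2-amido, C4-aroyl and C5-benzyl positions are dictated by the connectivity of 11.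

Step 5
Reactants: 13 N-[4-(4-methoxybenzoyl)-5-(4-methoxybenzyl)-1-methyl-1H-imidazol-2-yl]benzamide
Product: 14 [2-amino-5-(4-methoxybenzyl)-1-methyl-1H-imidazol-4-yl](4-methoxyphenyl)methanone
Conditions: 6 M HCl, 1,4-dioxane, 100 °C; then aq. NaOH to pH 10
Reagents that add atoms: none
Why: Acid hydrolysis of an N-heteroaryl amide: N3-protonation of the 2-amidoimidazole weakens the amide resonance so that water cleaves the benzoyl group, while the diaryl ketone, the two aryl methyl ethers and the imidazole ring are stable to hot aqueous HCl, and doing this before the reduction keeps acid away from the later carbinol.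

Step 6
Reactants: 14 [2-amino-5-(4-methoxybenzyl)-1-methyl-1H-imidazol-4-yl](4-methoxyphenyl)methanone
Product: 15 (R)-[2-amino-5-(4-methoxybenzyl)-1-methyl-1H-imidazol-4-yl](4-methoxyphenyl)methanol
Conditions: RuCl[(R,R)-TsDPEN](p-cymene) (2 mol %), HCO2Na, H2O/MeOH, 40 °C
Reagents that add atoms: none
Why: Noyori–Ikariya asymmetric transfer hydrogenation: the ruthenium hydride formed from formate passes hydride and the ligand N–H proton to the C=O in an outer-sphere six-membered transition state, in which the π-rich imidazolyl ring, coplanar with the carbonyl as a vinylogous amide, is taken to lie beside the η6-cymene (C–H/π contact) and the anisyl ring away from it, so that the (R,R) ligand directs hydride to the Si face and sets the R carbinol, and the near-neutral aqueous formate medium keeps the ionisable product alcohol intact.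

Step 7
Reactants: 15 (R)-[2-amino-5-(4-methoxybenzyl)-1-methyl-1H-imidazol-4-yl](4-methoxyphenyl)methanol; 16 1-methylparabanic acid
Product: 20 4-({4-[(R)-hydroxy(4-methoxyphenyl)methyl]-5-(4-methoxybenzyl)-1-methyl-1H-imidazol-2-yl}amino)-1-methyl-1H-imidazole-2,5-dione, via O-silyl imidate 17 (not isolated), via silylated carbinol 18 (not isolated), via silylated target 19 (not isolated)
Conditions: 16, N,O-bis(trimethylsilyl)acetamide (BSA), MeCN, rt; then 15, toluene, 110 °C; then MeOH, KF (cat.), rt
Reagents that add atoms: none
Why: Amidine formation by addition–elimination on an O-silyl imidate: silylation of the N3–H/C4=O lactam of 16 marks C4, next to the second carbonyl, as the electrophilic carbon, the exocyclic 2-amino group adds there and trimethylsilanol leaves to give the 4-amino-2,5-dione ring, while the carbinol travels as its trimethylsilyl ether under neutral conditions and is released by fluoride-catalysed methanolysis with its configuration untouched.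

**Compound list**

1 | 3-(4-methoxyphenyl)-1-propyne | COc1ccc(CC#C)cc1 | starting material
2 | N,4-dimethoxy-N-methylbenzamide | COc1ccc(C(=O)N(C)OC)cc1 | starting material
3 | lithium 3-(4-methoxyphenyl)prop-1-yn-1-ide | [Li]C#CCc1ccc(OC)cc1 | intermediate
4 | lithium 1-[methoxy(methyl)amino]-1,4-bis(4-methoxyphenyl)but-2-yn-1-olate (tetrahedral adduct) | [Li]OC(C#CCc1ccc(OC)cc1)(N(C)OC)c1ccc(OC)cc1 | intermediate
5 | 1,4-bis(4-methoxyphenyl)but-2-yn-1-one | COc1ccc(CC#CC(=O)c2ccc(OC)cc2)cc1 | intermediate
6 | 3-amino-5-phenyl-1,2,4-oxadiazole | Nc1noc(-c2ccccc2)n1 | starting material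
7 | ethyl N-(5-phenyl-1,2,4-oxadiazol-3-yl)formimidate | CCOC=Nc1noc(-c2ccccc2)n1 | intermediate
8 | N-methyl-5-phenyl-1,2,4-oxadiazol-3-amine | CNc1noc(-c2ccccc2)n1 | intermediate
9 | lithium methyl(5-phenyl-1,2,4-oxadiazol-3-yl)amide | [Li]N(C)c1noc(-c2ccccc2)n1 | intermediate
10 | lithium 1,4-bis(4-methoxyphenyl)-3-[methyl(5-phenyl-1,2,4-oxadiazol-3-yl)amino]buta-1,2-dien-1-olate | CN(c1noc(-c2ccccc2)n1)C(Cc1ccc(OC)cc1)=C=C(O[Li])c1ccc(OC)cc1 | intermediate
11 | (E)-1,4-bis(4-methoxyphenyl)-3-[methyl(5-phenyl-1,2,4-oxadiazol-3-yl)amino]but-2-en-1-one | CN(c1noc(-c2ccccc2)n1)/C(Cc1ccc(OC)cc1)=C/C(=O)c1ccc(OC)cc1 | intermediate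
12 | N-[4-(4-methoxybenzoyl)-5-(4-methoxybenzyl)-1-methyl-4H-imidazol-1-ium-2-yl]benzimidate (zwitterion) | C[N+]1=C(Cc2ccc(OC)cc2)C(C(=O)c2ccc(OC)cc2)N=C1N=C([O-])c1ccccc1 | intermediate
13 | N-[4-(4-methoxybenzoyl)-5-(4-methoxybenzyl)-1-methyl-1H-imidazol-2-yl]benzamide | COc1ccc(Cc2c(C(=O)c3ccc(OC)cc3)nc(NC(=O)c3ccccc3)n2C)cc1 | intermediate
14 | [2-amino-5-(4-methoxybenzyl)-1-methyl-1H-imidazol-4-yl](4-methoxyphenyl)methanone | COc1ccc(Cc2c(C(=O)c3ccc(OC)cc3)nc(N)n2C)cc1 | intermediate
15 | (R)-[2-amino-5-(4-methoxybenzyl)-1-methyl-1H-imidazol-4-yl](4-methoxyphenyl)methanol | COc1ccc(Cc2c([C@H](O)c3ccc(OC)cc3)nc(N)n2C)cc1 | intermediate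
16 | 1-methylparabanic acid (1-methylimidazolidine-2,4,5-trione) | CN1C(=O)NC(=O)C1=O | starting material
17 | 1-methyl-4-(trimethylsilyloxy)-1H-imidazole-2,5-dione | CN1C(=O)N=C(O[Si](C)(C)C)C1=O | intermediate
18 | (R)-4-[(4-methoxyphenyl)(trimethylsilyloxy)methyl]-5-(4-methoxybenzyl)-1-methyl-1H-imidazol-2-amine | COc1ccc(Cc2c([C@H](O[Si](C)(C)C)c3ccc(OC)cc3)nc(N)n2C)cc1 | intermediate
19 | 4-({4-[(R)-(4-methoxyphenyl)(trimethylsilyloxy)methyl]-5-(4-methoxybenzyl)-1-methyl-1H-imidazol-2-yl}amino)-1-methyl-1H-imidazole-2,5-dione | COc1ccc(Cc2c([C@H](O[Si](C)(C)C)c3ccc(OC)cc3)nc(NC3=NC(=O)N(C)C3=O)n2C)cc1 | intermediate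
20 | 4-({4-[(R)-hydroxy(4-methoxyphenyl)methyl]-5-(4-methoxybenzyl)-1-methyl-1H-imidazol-2-yl}amino)-1-methyl-1H-imidazole-2,5-dione (CNP0288484.1) | COc1ccc(Cc2c([C@H](O)c3ccc(OC)cc3)nc(NC3=NC(=O)N(C)C3=O)n2C)cc1 | target

**Step count and risks**

Total steps: 7. Longest linear sequence: 6 steps (1 → 5 → 11 → 13 → 14 → 15 → 20; the branch from 6 is equally long).

Most likely to fail:

Step 4. The neutral enamine carbon may be too weak a nucleophile to open the N–O bond at temperatures the substrate tolerates, and forcing the reaction with base would open the competing closure through the benzylic carbon. The fallback sets out from 6 and 5. Conjugate addition of the primary amine to the ynone (LiN(SiMe3)2, THF, −78 °C, AcOH quench) should give the hydrogen-bonded secondary enaminone (Z)-1,4-bis(4-methoxyphenyl)-3-[(5-phenyl-1,2,4-oxadiazol-3-yl)amino]but-2-en-1-one F1. NaOEt in DMF then runs the rearrangement in its documented anionic form, where only the α-carbon can attack, and should give N-[4-(4-methoxybenzoyl)-5-(4-methoxybenzyl)-1H-imidazol-2-yl]benzamide F2. Methylation of its anion (MeI, K2CO3, DMF) at the ring nitrogen remote from the aroyl group comes back to the route at 13, at the price of a regiochemical question that the main route avoids.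

Step 6. Facial discrimination between two aryl-type substituents may be poor or opposite to the model, turnover on the vinylogous-amide carbonyl may be slow, the 2-aminoimidazole may bind ruthenium, and the electron-rich carbinol may ionise and lose configuration. The fallback sets out from 14. NaBH4 in MeOH should give the racemic carbinol rac-[2-amino-5-(4-methoxybenzyl)-1-methyl-1H-imidazol-4-yl](4-methoxyphenyl)methanol F3. Its enantiomers are separated by preparative chromatography on a polysaccharide chiral stationary phase with a basic eluent, and the R enantiomer is 15.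

Step 3. Proton transfer from the benzylic–propargylic CH2 of the ynone to the lithium amide may outrun conjugate addition, with loss of the resulting allenone to oligomerisation or furan formation. The ambident amide may also add through a ring nitrogen, and the allenolate may close the ring prematurely (which would only deliver 13 early). The fallback sets out from 5. Hydrochlorination (LiCl, AcOH, rt) should give (Z)-3-chloro-1,4-bis(4-methoxyphenyl)but-2-en-1-one F4. A Buchwald–Hartwig-type C–N coupling of this β-chloroenone with 8 (Pd2(dba)3, Xantphos, Cs2CO3, 1,4-dioxane, 80 °C) comes back to the route at 11.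

**Further compounds**

F1 | step 4 | (Z)-1,4-bis(4-methoxyphenyl)-3-[(5-phenyl-1,2,4-oxadiazol-3-yl)amino]but-2-en-1-one | COc1ccc(C/C(Nc2noc(-c3ccccc3)n2)=C/C(=O)c2ccc(OC)cc2)cc1
F2 | step 4 | N-[4-(4-methoxybenzoyl)-5-(4-methoxybenzyl)-1H-imidazol-2-yl]benzamide | COc1ccc(Cc2[nH]c(NC(=O)c3ccccc3)nc2C(=O)c2ccc(OC)cc2)cc1
F3 | step 6 | rac-[2-amino-5-(4-methoxybenzyl)-1-methyl-1H-imidazol-4-yl](4-methoxyphenyl)methanol | COc1ccc(Cc2c(C(O)c3ccc(OC)cc3)nc(N)n2C)cc1
F4 | step 3 | (Z)-3-chloro-1,4-bis(4-methoxyphenyl)but-2-en-1-one | COc1ccc(C/C(Cl)=C/C(=O)c2ccc(OC)cc2)cc1
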